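## The problem

The target 13 is a flavan: a dihydropyran (ring C) fused to a phloroglucinol ring (ring A), with a 3-hydroxy-5-methoxyphenyl group (ring B) at C2. C2 is the only stereocentre and is S. No second centre can relay to it, so a reagent or catalyst must set it, and it must then survive to the end. Ring A is fully differentiated: its three oxygens are the ring ether O1, the 5-OH and the 7-OH, and the prenyl group must sit at C8, between O1 and O7, not at C6. Ring B carries one free phenol beside one methyl ether, so methyl ethers cannot serve as protecting groups anywhere. Both ring-B oxygens are meta to C1', so they do not stabilise positive charge at C2, yet they make the ring itself a strong Friedel–Crafts partner. The fragile parts are the prenyl olefin next to the 7-OH (acid closes it to a dimethylchroman; hydrogenation and oxidants attack it), the electron-rich ring A, and the free polyphenol under base and air. The enabling feature is that O1–C8a–C4a–C4 has the connectivity of an o-quinone methide and C3–C2(aryl) that of a styrene, with C4 already at the CH2 level. Ring C and its stereocentre can therefore be made in one cycloaddition.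

## Retrosynthesis

**13 from 12.** The last cut removes two O–Si bonds and one O–acyl bond. All three fall to methoxide in one operation. No acid reaches the prenyl group, no hydrogen is used, and no Lewis acid threatens the methyl ether. The forward step only has to go to completion under argon.

**12 from 11.** The prenyl C=C is cut back to a terminal allyl group (cross-metathesis with 2-methyl-2-butene). Carrying prenyl through the acid step was considered and set aside. The trisubstituted olefin is the most easily protonated and most nucleophilic C=C in the molecule, and it sits next to the free O1 phenol. An allyl group is inert there, which allows a strong chiral acid in the key step. The allyl group also arrives by a rearrangement that fixes its position (see 5).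

**11 from 6 and 9, through 10.** C3–C4 and O1–C2 are cut together, giving o-quinone methide 10 and styrene 9. Cutting O1–C2 alone or C4–C4a alone would leave an open chain whose stereocentre has to be made separately. This cut makes two bonds, ring C and C2 in one step, and splits the target into two achiral arenes of similar size. The forward reaction needs three things:
- The quinone methide must form on one side only. This holds because only the O1 phenol of 6 is free.
- The vinyl group of 9 must outcompete every arene. A free ring-B phenol was rejected because acid-bound o-quinone methides alkylate phenols readily at carbon; the acetate in 9 reduces ring B to anisole-level reactivity.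
- The catalyst must select one face and one orientation of the styrene.

**6 from 5.** The C4 oxidation level is adjusted: the labile salicyl alcohol 6 comes from the stable salicylaldehyde 5 by hydride reduction, immediately before use. The formyl group also serves earlier as the blocking group at one ortho position.

**5 from 3, through 4.** The C8–CH2 bond is cut back to an O-allyl ether (Claisen rearrangement via dienone 4). Direct C-prenylation of 1 followed by selective protection would depend on a rate difference between two ortho hydroxyls. Here the [3,3] shift places the carbon chain next to the very oxygen it frees, so the O1/C8 relationship is fixed by mechanism.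

**3 from 2 from 1.** One O–allyl and two O–Si bonds are cut. Aldehyde 1 is symmetric, so bis-silylation can give only one product, 2, whose last hydroxyl is chelated. That hydroxyl is then allylated under neutral conditions.

**9 from 8 from 7.** The acetate is removed and the vinyl C=C is cut by a Wittig transform. Aldehyde 7 already carries the OH/OMe pattern of ring B.

## Roads not taken

Alternative 1: The cut is C4–C4a. In the forward step, cathodic reduction of the redox-active ester A2 with a nickel–bipyridine catalyst would give a primary C4 radical. Nickel would couple it with the C4a bromide and close ring C to A1, the tris(methoxymethyl) ether of 13.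
- Merits: C2 is set beforehand by reagent-controlled chemistry, ring B is a bystander, and the closure is intramolecular.
- Weak points: the bromide sits between an acetal oxygen and the aryloxy oxygen on a trioxygenated ring, which is unfavourable for oxidative addition to low-valent nickel. The O1–C2 ether of A2 must be made by inversion at a benzylic carbinol with a phenol flanked by bromine and prenyl. The radical can be lost to hydrogen abstraction. Ring A still needs its oxygens differentiated, plus a bromination. The acetals must finally be removed with acid next to the prenyl group. The longest linear sequence would be about twelve steps.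
- Comparison: this road is stronger on stereochemical certainty. The chosen plan answers with one step that makes both bonds, the ring and the stereocentre, a seven-step longest sequence, and a reserve route for step 7 that uses the same reduction-and-inversion logic.

Alternative 2: The cut removes three ring-A bonds (C8a–C8, C7–C6, C4a–C8a). In the forward step, thermolysis of cyclobutenone A4 with siloxyalkyne A5 (Danheiser benzannulation) would give phenol A3.
- Merits: the substitution pattern of ring A is assembled with complete positional control, and the C8a hydroxyl emerges free and distinct from O5 and O7.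
- Weak points: A4, a 4-alkyl cyclobutenone carrying the whole chiral chain, needs a long synthesis of its own. This class gives fully substituted phenols least efficiently. In A3 ring C is still open, so a closure with inversion at the benzylic carbinol and a triple desilylation remain. A ring that can be bought as 1 is built from scratch.
- Comparison: regiochemical security is equal or better. The chosen plan gets the same security from the Claisen rearrangement in three steps from 1, and its key step delivers ring C and C2, which A3 lacks.

Alternative 3: The cut removes two ring-B bonds (C1'–C6', C4'–C5'). In the forward step, dimethyl malonate A8 and NaOMe would add to enone A7, and Claisen closure would give dione ester A6. Decarboxylation, enol-ether formation and dehydrogenation would follow.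
- Merits: the OH/OMe difference of ring B is built in, and ring B is not an arene while bonds are made, so its Friedel–Crafts reactivity is irrelevant.
- Weak points: A7 must already be an enantiopure 2-substituted chroman, so the stereochemical problem is moved, not solved. Its C2–H is γ to the ketone, and methoxide can epimerise it through the dienolate. A6 is a mixture. The final dehydrogenation needs iodine, a quinone or hot palladium, each of which attacks the prenyl group or ring A. Acid is again needed for the acetals.
- Comparison: this is conceptually the neatest answer to ring-B differentiation. The chosen plan sets against it only that 7 is bought with the pattern in place, and it is shorter and milder elsewhere.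

Key step: step 7

Assumption: the sense of induction of the chiral acid in step 7 cannot be derived beforehand; the route is written for the enantiomer of the acid that a trial shows to give the (2S)-flavan. Flavan numbering is used throughout, and 1 and 7 are taken as commercial.

## Route

Step 1
Reactants: 1 2,4,6-trihydroxybenzaldehyde
Product: 2 2-hydroxy-4,6-bis[(tert-butyldimethylsilyl)oxy]benzaldehyde
Conditions: TBSCl (2.1 equiv), imidazole, DMF, 0 °C to rt
Reagents that add atoms: tert-butyldimethylsilyl chloride, C[Si](C)(Cl)C(C)(C)C
Why: Silyl ether formation; the unchelated 4-OH and one of the two equivalent ortho hydroxyls react, the remaining ortho-OH is held in a hydrogen bond to the formyl oxygen and reacts far more slowly, and the symmetry of 1 allows only one bis-ether.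

Step 2
Reactants: 2 2-hydroxy-4,6-bis[(tert-butyldimethylsilyl)oxy]benzaldehyde
Product: 3 2-(allyloxy)-4,6-bis[(tert-butyldimethylsilyl)oxy]benzaldehyde
Conditions: allyl alcohol, PPh3, diisopropyl azodicarboxylate, THF, 0 °C to rt
Reagents that add atoms: allyl alcohol, C=CCO
Why: Mitsunobu etherification; the chelated phenol is acidic enough to protonate the betaine and is alkylated on oxygen, and the neutral conditions avoid the phenoxide-induced silyl transfer that a carbonate base could cause with aryl silyl ethers ortho and para to a formyl group.

Step 3
Reactants: 3 2-(allyloxy)-4,6-bis[(tert-butyldimethylsilyl)oxy]benzaldehyde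
Product: 5 3-allyl-2-hydroxy-4,6-bis[(tert-butyldimethylsilyl)oxy]benzaldehyde, via ortho-dienone 4 (not isolated)
Conditions: PhNEt2, 190 °C, sealed tube, argon
Reagents that add atoms: none
Why: Aromatic Claisen rearrangement; the [3,3] shift delivers the allyl group to the only free ortho carbon, which both silyloxy groups activate, and dienone 4 tautomerises to the chelated phenol, so the carbon chain ends next to the oxygen that is set free.

Step 4
Reactants: 5 3-allyl-2-hydroxy-4,6-bis[(tert-butyldimethylsilyl)oxy]benzaldehyde
Product: 6 2-allyl-6-(hydroxymethyl)-3,5-bis[(tert-butyldimethylsilyl)oxy]phenol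
Conditions: NaBH4, THF/MeOH, −10 °C; pH 7 phosphate buffer; used crude at once
Reagents that add atoms: none
Why: Borohydride reduction of the aldehyde to the benzylic alcohol; low temperature, short contact and a buffered quench limit over-reduction through the phenoxide and migration of the ortho silyl group, and the acid-labile product is not chromatographed.

Step 5
Reactants: 7 3-hydroxy-5-methoxybenzaldehyde
Product: 8 3-methoxy-5-vinylphenol
Conditions: Ph3PCH3Br (2.5 equiv), KOtBu (2.5 equiv), THF, 0 °C to rt
Reagents that add atoms: methyltriphenylphosphonium bromide, C[P+](c1ccccc1)(c1ccccc1)c1ccccc1.[Br-]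
Why: Wittig methylenation; the first equivalent of ylide is consumed by the phenol, and the phenoxide aldehyde still olefinates with the unstabilised ylide.

Step 6
Reactants: 8 3-methoxy-5-vinylphenol
Product: 9 3-methoxy-5-vinylphenyl acetate
Conditions: Ac2O, pyridine, 4-dimethylaminopyridine (cat.), CH2Cl2, 0 °C
Reagents that add atoms: acetic anhydride, CC(=O)OC(C)=O
Why: Acylation of the phenol; the acetate removes the hydrogen-bond handle and most of the π-donation that would make ring B a Friedel–Crafts partner in step 7, so the vinyl group becomes the most nucleophilic site of 9, and it leaves later together with the silyl groups.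

Step 7
Reactants: 6 2-allyl-6-(hydroxymethyl)-3,5-bis[(tert-butyldimethylsilyl)oxy]phenol; 9 3-methoxy-5-vinylphenyl acetate
Product: 11 3-[(2S)-8-allyl-5,7-bis[(tert-butyldimethylsilyl)oxy]chroman-2-yl]-5-methoxyphenyl acetate, via o-quinone methide 10 (not isolated)
Conditions: 3,3'-bis(2,4,6-triisopropylphenyl)-1,1'-binaphthalene-2,2'-diyl N-triflylphosphoramide (5 mol%, the enantiomer that gives the (2S)-flavan), 9 (4 equiv), 5 Å MS, toluene, −20 °C, slow addition of 6
Reagents that add atoms: none
Why: Inverse-demand hetero-Diels–Alder reaction: the acid protonates the benzylic hydroxyl of 6, water leaves with help from the free ortho-OH and the two silyloxy donors, and o-quinone methide 10 stays hydrogen-bonded or ion-paired to the chiral phosphoramide anion. The terminal CH2 of 9 bonds to the exocyclic methylene (C3–C4) while O1 closes onto the benzylic carbon (O1–C2), a concerted but asynchronous [4+2] cycloaddition that forms the six-membered ring C. The closest known reaction type is the chiral Brønsted acid-catalysed cycloaddition of o-quinone methides, made in situ from o-hydroxybenzyl alcohols, with styrenes. Regiochemistry follows the polarisation of both partners, and because only the O1 phenol is free the quinone methide forms on one side only, so the allyl group ends at C8. C2 is the only new stereocentre and is set by the catalyst, whose 3,3'-aryl groups shield one face of the bound heterodiene and admit the styrene in one (endo) orientation; since C4 is CH2, both face selection and endo/exo selection must be high. Chemoselectivity rests on the substrates: the acetate mutes ring B, the allyl group is a much poorer nucleophile and much harder to protonate than a prenyl group, and the two silyl groups shield C6 against self-condensation, while slow addition of 6 to excess 9 keeps 10 dilute. The product should not ionise at C2 under the acid, because ring B has no ortho or para donor.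

Step 8
Reactants: 11 3-[(2S)-8-allyl-5,7-bis[(tert-butyldimethylsilyl)oxy]chroman-2-yl]-5-methoxyphenyl acetate
Product: 12 3-[(2S)-5,7-bis[(tert-butyldimethylsilyl)oxy]-8-(3-methylbut-2-en-1-yl)chroman-2-yl]-5-methoxyphenyl acetate
Conditions: 2-methyl-2-butene (excess), second-generation Grubbs catalyst RuCl2(=CHPh)(PCy3)(H2IMes) (5 mol%), CH2Cl2, 40 °C
Reagents that add atoms: 2-methyl-2-butene, CC=C(C)C
Why: Olefin cross-metathesis of an allyl arene with 2-methyl-2-butene, the standard conversion of allyl into prenyl; the excess of the trisubstituted olefin suppresses homodimerisation, propene escapes, and acetate, silyl ethers and C2 are not touched.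

Step 9
Reactants: 12 3-[(2S)-5,7-bis[(tert-butyldimethylsilyl)oxy]-8-(3-methylbut-2-en-1-yl)chroman-2-yl]-5-methoxyphenyl acetate
Product: 13 (2S)-2-(3-hydroxy-5-methoxyphenyl)-8-(3-methylbut-2-en-1-yl)chroman-5,7-diol
Conditions: K2CO3, degassed MeOH/THF, rt, argon; aq. NH4Cl
Reagents that add atoms: none
Why: Base-mediated methanolysis; methoxide cleaves the aryl acetate quickly and the two aryl silyl ethers more slowly (phenoxide is a good leaving group on silicon), no acid reaches the prenyl group, the methyl ether is inert, and C2 cannot epimerise because ring B offers no quinone methide pathway for opening the pyran.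

## Compound list

1 | 2,4,6-trihydroxybenzaldehyde | O=Cc1c(O)cc(O)cc1O | starting material
2 | 2-hydroxy-4,6-bis[(tert-butyldimethylsilyl)oxy]benzaldehyde | O=Cc1c(O)cc(O[Si](C)(C)C(C)(C)C)cc1O[Si](C)(C)C(C)(C)C | intermediate
3 | 2-(allyloxy)-4,6-bis[(tert-butyldimethylsilyl)oxy]benzaldehyde | O=Cc1c(OCC=C)cc(O[Si](C)(C)C(C)(C)C)cc1O[Si](C)(C)C(C)(C)C | intermediate
4 | ortho-dienone 5-allyl-2,4-bis[(tert-butyldimethylsilyl)oxy]-6-oxocyclohexa-1,3-diene-1-carbaldehyde (racemic, not isolated) | O=CC1=C(O[Si](C)(C)C(C)(C)C)C=C(O[Si](C)(C)C(C)(C)C)C(CC=C)C1=O | intermediate
5 | 3-allyl-2-hydroxy-4,6-bis[(tert-butyldimethylsilyl)oxy]benzaldehyde | O=Cc1c(O)c(CC=C)c(O[Si](C)(C)C(C)(C)C)cc1O[Si](C)(C)C(C)(C)C | intermediate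
6 | 2-allyl-6-(hydroxymethyl)-3,5-bis[(tert-butyldimethylsilyl)oxy]phenol | OCc1c(O)c(CC=C)c(O[Si](C)(C)C(C)(C)C)cc1O[Si](C)(C)C(C)(C)C | intermediate
7 | 3-hydroxy-5-methoxybenzaldehyde | COc1cc(O)cc(C=O)c1 | starting material
8 | 3-methoxy-5-vinylphenol | C=Cc1cc(O)cc(OC)c1 | intermediate
9 | 3-methoxy-5-vinylphenyl acetate | C=Cc1cc(OC(C)=O)cc(OC)c1 | intermediate
10 | o-quinone methide 2-allyl-3,5-bis[(tert-butyldimethylsilyl)oxy]-6-methylenecyclohexa-2,4-dien-1-one (not isolated) | C=C1C(=O)C(CC=C)=C(O[Si](C)(C)C(C)(C)C)C=C1O[Si](C)(C)C(C)(C)C | intermediate
11 | 3-[(2S)-8-allyl-5,7-bis[(tert-butyldimethylsilyl)oxy]chroman-2-yl]-5-methoxyphenyl acetate | COc1cc(OC(C)=O)cc([C@@H]2CCc3c(O[Si](C)(C)C(C)(C)C)cc(O[Si](C)(C)C(C)(C)C)c(CC=C)c3O2)c1 | intermediate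
12 | 3-[(2S)-5,7-bis[(tert-butyldimethylsilyl)oxy]-8-(3-methylbut-2-en-1-yl)chroman-2-yl]-5-methoxyphenyl acetate | COc1cc(OC(C)=O)cc([C@@H]2CCc3c(O[Si](C)(C)C(C)(C)C)cc(O[Si](C)(C)C(C)(C)C)c(CC=C(C)C)c3O2)c1 | intermediate
13 | (2S)-2-(3-hydroxy-5-methoxyphenyl)-8-(3-methylbut-2-en-1-yl)chroman-5,7-diol | COc1cc(O)cc([C@@H]2CCc3c(O)cc(O)c(CC=C(C)C)c3O2)c1 | target

## Step count and least certain steps

Total: 9 steps. Longest linear sequence: 7 steps (steps 1, 2, 3, 4, 7, 8, 9).

**Step 7 (key step).** Two processes may fail. The cycloaddition may be slow, because 9 carries two inductively withdrawing meta oxygens and 10 is a donor-stabilised quinone methide; 10 would then dimerise or alkylate ring A of a second molecule. Face and endo/exo discrimination may also be poor, because the diene terminus is an unsubstituted CH2. The fallback keeps the C3–C4 bond formation through 10 but uses a much stronger π-nucleophile and sets C2 by ketone reduction. Tsuji–Wacker oxidation of 9 (PdCl2, CuCl, O2, DMF/H2O) gives 3-acetyl-5-methoxyphenyl acetate F1. TMSOTf/Et3N converts it into 3-methoxy-5-[1-(trimethylsilyloxy)vinyl]phenyl acetate F2. Reaction of 6 with F2 under (PhO)2P(O)OH catalysis (Mukaiyama–Michael addition to 10, desilylation on work-up) gives the ketone 3-[3-[3-allyl-2-hydroxy-4,6-bis[(tert-butyldimethylsilyl)oxy]phenyl]propanoyl]-5-methoxyphenyl acetate F3. Asymmetric transfer hydrogenation with RuCl[(R,R)-TsDPEN](p-cymene) (TsDPEN = N-tosyl-1,2-diphenylethylenediamine) in HCO2H/Et3N leaves the allyl group alone. By analogy with acetophenone-type ketones it should give the carbinol 3-[(1R)-3-[3-allyl-2-hydroxy-4,6-bis[(tert-butyldimethylsilyl)oxy]phenyl]-1-hydroxypropyl]-5-methoxyphenyl acetate F4. Intramolecular Mitsunobu etherification (PPh3, diisopropyl azodicarboxylate) then closes ring C with inversion. This fallback sets out from 6 and 9 and returns at 11.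

**Step 4.** The phenoxide may expel the benzylic oxygen, and hydride then over-reduces to the C-methyl compound. The ortho silyl group may migrate to the benzylic oxygen, which would free the second ortho phenol and lose the regiocontrol. The product may also self-condense on isolation. The fallback avoids the free salicyl alcohol altogether. Aldehyde 5, trimethyl orthoformate and 9 are combined under the acid of step 7, using the enantiomer that gives the 2S product here. The aldehyde enters as its O-methyl oxocarbenium ion, a quinone methide equivalent, and the same two bonds form to give 3-[(2S)-8-allyl-5,7-bis[(tert-butyldimethylsilyl)oxy]-4-methoxychroman-2-yl]-5-methoxyphenyl acetate F5 as a mixture at C4. Ionic hydrogenation (Et3SiH, BF3·OEt2, CH2Cl2, −78 °C) removes the 4-methoxy group through the ring-A-stabilised benzylic cation. This fallback sets out from 5 and 9 and returns at 11.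

**Step 3.** At 190 °C the allyl group may attack the formyl-bearing carbon and shift on to the para position, which would become C6. Deformylation or silyl loss may also occur. The fallback introduces the C8 substituent by direct C-alkylation of the symmetric starting material. Compound 1 is C-prenylated with prenyl bromide and DBU in THF to give 2,4,6-trihydroxy-3-(3-methylbut-2-en-1-yl)benzaldehyde F6. Two equivalents of TBSCl/imidazole should silylate the 4-OH and the less hindered ortho-OH to give 2-hydroxy-3-(3-methylbut-2-en-1-yl)-4,6-bis[(tert-butyldimethylsilyl)oxy]benzaldehyde F7; the regiochemistry would have to be proven by NOE. NaBH4 gives 2-(hydroxymethyl)-6-(3-methylbut-2-en-1-yl)-3,5-bis[(tert-butyldimethylsilyl)oxy]phenol F8. F8 undergoes the cycloaddition of step 7 with 9, now with the weaker 3,3'-bis(2,4,6-triisopropylphenyl)-1,1'-binaphthalene-2,2'-diyl hydrogen phosphate (the enantiomer that gives 12) because the prenyl olefin is present, and step 8 falls away. This fallback sets out from 1 and returns at 12.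

**Step 9.** Cleavage of the hindered 7-O-silyl ether next to the prenyl group may be incomplete, and the phloroglucinol phenoxides may oxidise during long exposure to base. The fallback removes the two kinds of protecting group by two different mechanisms. Bu4NF buffered with AcOH in THF at 0 °C cleaves both silyl ethers of 12 and gives 3-[(2S)-5,7-dihydroxy-8-(3-methylbut-2-en-1-yl)chroman-2-yl]-5-methoxyphenyl acetate F9. Brief ammonolysis (NH3 in MeOH, 0 °C) then removes the acetate. This fallback sets out from 12 and returns at 13.

## Further compounds

F1 | step 7 | 3-acetyl-5-methoxyphenyl acetate | CC(=O)c1cc(OC)cc(OC(C)=O)c1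
F2 | step 7 | 3-methoxy-5-[1-(trimethylsilyloxy)vinyl]phenyl acetate | C=C(O[Si](C)(C)C)c1cc(OC)cc(OC(C)=O)c1
F3 | step 7 | 3-[3-[3-allyl-2-hydroxy-4,6-bis[(tert-butyldimethylsilyl)oxy]phenyl]propanoyl]-5-methoxyphenyl acetate | COc1cc(OC(C)=O)cc(C(=O)CCc2c(O[Si](C)(C)C(C)(C)C)cc(O[Si](C)(C)C(C)(C)C)c(CC=C)c2O)c1
F4 | step 7 | 3-[(1R)-3-[3-allyl-2-hydroxy-4,6-bis[(tert-butyldimethylsilyl)oxy]phenyl]-1-hydroxypropyl]-5-methoxyphenyl acetate | COc1cc(OC(C)=O)cc([C@H](O)CCc2c(O[Si](C)(C)C(C)(C)C)cc(O[Si](C)(C)C(C)(C)C)c(CC=C)c2O)c1
F5 | step 4 | 3-[(2S)-8-allyl-5,7-bis[(tert-butyldimethylsilyl)oxy]-4-methoxychroman-2-yl]-5-methoxyphenyl acetate (both C4 epimers) | COc1cc(OC(C)=O)cc([C@@H]2CC(OC)c3c(O[Si](C)(C)C(C)(C)C)cc(O[Si](C)(C)C(C)(C)C)c(CC=C)c3O2)c1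
F6 | step 3 | 2,4,6-trihydroxy-3-(3-methylbut-2-en-1-yl)benzaldehyde | O=Cc1c(O)cc(O)c(CC=C(C)C)c1O
F7 | step 3 | 2-hydroxy-3-(3-methylbut-2-en-1-yl)-4,6-bis[(tert-butyldimethylsilyl)oxy]benzaldehyde | O=Cc1c(O)c(CC=C(C)C)c(O[Si](C)(C)C(C)(C)C)cc1O[Si](C)(C)C(C)(C)C
F8 | step 3 | 2-(hydroxymethyl)-6-(3-methylbut-2-en-1-yl)-3,5-bis[(tert-butyldimethylsilyl)oxy]phenol | OCc1c(O)c(CC=C(C)C)c(O[Si](C)(C)C(C)(C)C)cc1O[Si](C)(C)C(C)(C)C
F9 | step 9 | 3-[(2S)-5,7-dihydroxy-8-(3-methylbut-2-en-1-yl)chroman-2-yl]-5-methoxyphenyl acetate | COc1cc(OC(C)=O)cc([C@@H]2CCc3c(O)cc(O)c(CC=C(C)C)c3O2)c1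
A1 | alternative 1 | (2S)-5,7-bis(methoxymethoxy)-2-[3-methoxy-5-(methoxymethoxy)phenyl]-8-(3-methylbut-2-en-1-yl)chroman | COc1cc(OCOC)cc([C@@H]2CCc3c(OCOC)cc(OCOC)c(CC=C(C)C)c3O2)c1
A2 | alternative 1 | 1,3-dioxoisoindolin-2-yl (4S)-4-[2-bromo-3,5-bis(methoxymethoxy)-6-(3-methylbut-2-en-1-yl)phenoxy]-4-[3-methoxy-5-(methoxymethoxy)phenyl]butanoate | COc1cc(OCOC)cc([C@H](CCC(=O)ON2C(=O)c3ccccc3C2=O)Oc2c(Br)c(OCOC)cc(OCOC)c2CC=C(C)C)c1
A3 | alternative 2 | 2-[(3R)-3-[3-methoxy-5-(triisopropylsilyloxy)phenyl]-3-(triethylsilyloxy)propyl]-6-(3-methylbut-2-en-1-yl)-3,5-bis(triisopropylsilyloxy)phenol | Oc1c(CC=C(C)C)c(O[Si](C(C)C)(C(C)C)C(C)C)cc(O[Si](C(C)C)(C(C)C)C(C)C)c1CC[C@@H](O[Si](CC)(CC)CC)c1cc(OC)cc(O[Si](C(C)C)(C(C)C)C(C)C)c1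
A4 | alternative 2 | 4-[(3R)-3-[3-methoxy-5-(triisopropylsilyloxy)phenyl]-3-(triethylsilyloxy)propyl]-3-(triisopropylsilyloxy)cyclobut-2-en-1-one | O=C1C=C(O[Si](C(C)C)(C(C)C)C(C)C)C1CC[C@@H](O[Si](CC)(CC)CC)c1cc(OC)cc(O[Si](C(C)C)(C(C)C)C(C)C)c1
A5 | alternative 2 | triisopropyl[(5-methylhex-4-en-1-yn-1-yl)oxy]silane | CC(C)=CCC#CO[Si](C(C)C)(C(C)C)C(C)C
A6 | alternative 3 | methyl 6-[(2S)-5,7-bis(methoxymethoxy)-8-(3-methylbut-2-en-1-yl)chroman-2-yl]-2,4-dioxocyclohexane-1-carboxylate | COC(=O)C1C(=O)CC(=O)CC1[C@@H]3CCc2c(OCOC)cc(OCOC)c(CC=C(C)C)c2O3
A7 | alternative 3 | (E)-4-[(2S)-5,7-bis(methoxymethoxy)-8-(3-methylbut-2-en-1-yl)chroman-2-yl]but-3-en-2-one | CC(=O)/C=C/[C@@H]1CCc2c(OCOC)cc(OCOC)c(CC=C(C)C)c2O1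
A8 | alternative 3 | dimethyl malonate | COC(=O)CC(=O)OC
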